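## Structural features

The target is a flavanone: benzo ring A is fused to the dihydropyran-4-one ring C, and C2 of ring C carries the phenyl ring B. Ring A is fully substituted: hydroxyls on C5 and C7, a 3-methylbut-2-enoyl group on C8, and on C6 a methylene bridge to C3 of a 6-ethyl-4-hydroxy-5-methyl-2-pyranone. C2 (S) is the only stereocentre and has no stereogenic neighbour. It is a benzylic ether carbon beta to the C4 ketone, so it is lost whenever ring C opens to the 2'-hydroxychalcone, which base brings about easily. Other fragile points are the C8 enone, which can close onto the 7-hydroxyl to a 2,2-dimethylchromanone under acid or base, the acidic pyranone enol (a vinylogous carboxylic acid), and the very electron-rich ring A. The real difficulty is to place four different groups on a phloroglucinol core without regiochemical ambiguity and to create C2 as one enantiomer under conditions that never reopen ring C, with the C8 acyl group arriving last under neutral conditions. Two features help. First, O1 is para to the C6 arm, so ring A without C4 and without the C8 acyl group is mirror-symmetric about the C6–C8a axis. Second, C2 bears one hydrogen, a phenyl ring and O1, which is the pattern of a benzyl ether carbon on O1, while C3 is the alpha-carbon of the C4 ketone; the key step uses this by inserting a keto-carbenoid at C3 into a benzylic C–H bond of the O1 benzyl ether.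

## Logic of the disconnections

18 to 17: the C8–C(acyl) bond is cut and the acyl group is returned to O7. The enone beside a free phenol tolerates neither Lewis acid nor base, whereas an O-to-C acyl shift can be driven by light alone. The gain is that the last C–C bond needs no reagent. The forward step must be regioselective, which the substitution pattern secures (C8 is the only hydrogen-bearing position ortho or para to O7), and must be photochemically efficient despite the chelated aryl ketone.

17 to 15 and 16: the ester C–O bond is cut. This separates a five-carbon acyl unit from the complete polyphenol. The forward step must acylate O7 and not the chelated 5-hydroxyl or the pyranone enol.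

15 to 14: three O–Si bonds are cut. The two phenols and the pyranone enol must be masked during enolate and carbenoid chemistry, and one reagent should remove all three. The forward step must not become basic, or ring C opens.

14 to 13: the C2–C3 bond is cut, which opens ring C and removes the stereocentre. The precursor is an achiral aryl diazomethyl ketone whose O1 benzyl group already contains C2 and ring B. The forward step must prefer 1,6 C–H insertion over ylide formation at O1 and must distinguish two enantiotopic hydrogens.

13 to 11 (through 12): the C=N2 bond is cut, leaving a methyl ketone. The forward step must activate the methyl group without disturbing the silyl ethers or the pyranone side chains.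

11 to 10: the three O–Si bonds are cut, leaving free hydroxyls. The forward step must silylate a chelated, doubly flanked phenol, which calls for a silyl triflate.

10 to 8 (through 9): the C4a–C4 aryl–acetyl bond is cut. The resulting arene is symmetric, so its two free positions are equivalent and the acylation cannot give a regioisomer. The forward step must acylate a polyphenol on carbon and spare the benzyl ether.

8 to 6 and 3 (through 7): the bond between the bridge methylene and C3 of the pyranone is cut. The bridge carbon is an aldehyde carbon in 6, which fixes the arm para to the benzyl ether. The forward step must condense a deactivated aldehyde and reduce the alkylidene before it reacts further.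

6 to 4 and 5: the O–CH2 bond of the benzyl ether is cut. The forward step must alkylate only the hydroxyl para to the formyl group.

3 to 1 and 2: the C3–C4... ring bonds C4–C5 and O1–C2 of the pyranone are cut, giving a symmetrical ketone and a three-carbon diacyl unit. The symmetry of 1 removes any regiochemical question in the annulation.

## Other disconnections considered

Alternative 1: The cut is the O1–C8a aryl ether bond. In the forward step the benzylic alkoxide of the (S)-beta-hydroxy ketone A2 attacks C8a, which bears fluorine between two acyl groups, and expels fluoride by addition–elimination to give A1.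
- In its favour: C2 is made beforehand by a well-understood asymmetric aldol or reduction, and the ring closure neither forms nor breaks a bond at C2. On stereocontrol this is the better plan. The C8 acyl group is already present and acts as an activating group, so no late acylation is needed, which is also better than the chosen plan.
- Against it here: A1 has methyl ethers on O5 and O7 and no arm on C6. Two aryl methyl ethers must then be cleaved with a strong Lewis acid in the presence of the enone and the stereocentre, and the pyranonylmethyl group must be attached afterwards. The alkoxide of A2 can also undergo retro-aldol cleavage or dehydrate to a chalcone. The pentasubstituted fluoroarene with two different acyl groups needs its own regiocontrolled synthesis.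
- Comparison: structurally A1 is further from the target than 14. Mechanistically its closure is the more predictable. In step economy it is expected to be longer.

Alternative 2: The cuts are C3–C4 and O1–C2. In the forward step the ortho-hydroxybenzaldehyde A4 condenses with an orthoformate under a confined chiral Brønsted acid to a methoxy ortho-quinone methide (an oxocarbenium ion), which adds across styrene A5 to give the 4-methoxyflavan A3.
- In its favour: two bonds and ring C form in one convergent step from a commodity alkene, the arm is already in place, and no diazo compound is handled. In convergence and reagent safety it is the better plan.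
- Against it here: C4 arrives as a methyl ether and must be hydrolysed and oxidised to the ketone at a benzylic position of a very electron-rich ring. The C4 stereocentre is made only to be destroyed. The two benzyloxy donors and the free pyranone enol make the cation less electrophilic toward an unactivated alkene.
- Comparison: after hydrogenolysis of the benzyl ethers the end game is the same as in the chosen plan, so the two are equal there. The ring construction is shorter, but the redox correction adds steps. The enantiocontrol rests on a specialised catalyst and an unusual substrate, a risk comparable to that of the insertion.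

Alternative 3: The cut is C4–C4a. In the forward step the (S)-3-aryloxy-3-phenylpropanoic acid A7 is activated and acylates one of the two ring carbons ortho to the ether oxygen, giving A6, which is the same compound as 15.
- In its favour: the aryl ether is symmetric, so regiochemistry is not an issue; this is the same symmetry that the chosen plan uses in step 4. The product is 15 itself, so the two plans are equal from there on. No diazo compound and no rhodium are needed, which is better for scale.
- Against it here: the C2–O bond of A7 is a benzylic aryl ether beta to an activated carboxyl group. Under acylating acid it can ionise or eliminate to a cinnamoyl species and a phenol that recombine without stereocontrol, so the preset configuration is at risk in the key step itself. Making A7 requires O-alkylation of one hydroxyl among four acidic ones with a secondary benzylic electrophile that eliminates easily, so protecting groups return.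
- Comparison: the acylation is robust but stereochemically unsafe, and the step count is expected to be similar.

Key step: step 7

Assumption: Rh2(PTTL)4 is used as the enantiomer that delivers the 2S configuration (ring positions are in flavanone numbering).

The phenols and the pyranone enol are carried as triisopropylsilyl ethers and not as tert-butyldimethylsilyl ethers. The pyranone silyl ether is a vinylogous silyl ester that must survive aqueous amine in step 6, an ortho-silyloxy group beside a lithium enolate can migrate, and a bulkier silyl group on O5 is a poorer partner for the carbenoid.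

## Route

Step 1
Reactants: 1 3-pentanone; 2 malonyl dichloride
Product: 3 6-ethyl-4-hydroxy-5-methyl-2H-pyran-2-one
Conditions: neat, 1 in excess, rt, 2–3 d; crystallisation
Reagents that add atoms: none
Why: Pyranone annulation of a ketone with malonyl dichloride: one acyl chloride C-acylates the enol of 1 and the other O-acylates the new enol; because 1 is symmetrical only one pattern can form (former alpha-carbon becomes C5 with methyl, carbonyl carbon becomes C6 with ethyl).

Step 2
Reactants: 4 2,4,6-trihydroxybenzaldehyde; 5 benzyl bromide
Product: 6 4-(benzyloxy)-2,6-dihydroxybenzaldehyde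
Conditions: 5 (1.0 equiv), NaHCO3 (1.2 equiv), DMF, rt to 40 °C
Reagents that add atoms: none
Why: Williamson etherification under bicarbonate; the 4-hydroxyl is para to the formyl group, the most acidic and the one not tied up in a hydrogen bond to the carbonyl, so one equivalent of 5 should react there first, as is usual for 4-O-alkylation of 2,4-dihydroxyaryl carbonyl compounds.

Step 3
Reactants: 6 4-(benzyloxy)-2,6-dihydroxybenzaldehyde; 3 6-ethyl-4-hydroxy-5-methyl-2H-pyran-2-one
Product: 8 3-{[4-(benzyloxy)-2,6-dihydroxyphenyl]methyl}-6-ethyl-4-hydroxy-5-methyl-2H-pyran-2-one, via the arylidene pyrandione 7 (not isolated)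
Conditions: Hantzsch ester (diethyl 2,6-dimethyl-1,4-dihydropyridine-3,5-dicarboxylate, 1.2 equiv), L-proline (20 mol%), EtOH, 40 °C
Reagents that add atoms: none
Why: Three-component reductive Knoevenagel alkylation: proline-mediated condensation at C3 of the pyranone gives 7, whose electron-poor exocyclic double bond should accept hydride from the Hantzsch ester before it can add a second pyranone; the former aldehyde carbon becomes the bridge, so the arm sits para to the benzyl ether by construction.

Step 4
Reactants: 8 3-{[4-(benzyloxy)-2,6-dihydroxyphenyl]methyl}-6-ethyl-4-hydroxy-5-methyl-2H-pyran-2-one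
Product: 10 3-{[3-acetyl-4-(benzyloxy)-2,6-dihydroxyphenyl]methyl}-6-ethyl-4-hydroxy-5-methyl-2H-pyran-2-one, via the ketiminium chloride 9 (not isolated)
Conditions: MeCN (5 equiv), ZnCl2 (1 equiv), HCl (g), Et2O–dioxane, 0 °C; then H2O, 80 °C
Reagents that add atoms: acetonitrile, CC#N; water, O; hydrogen chloride, Cl (enters 9 only)
Why: Houben–Hoesch acylation of a phloroglucinol mono-ether; the two free ring positions are equivalent by symmetry and each lies ortho to a hydroxyl and to the benzyl ether, so only one ketiminium salt can form and it deactivates the ring against a second attack; the pyranone has no free nucleophilic carbon and the benzyl ether should tolerate anhydrous HCl at 0 °C.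

Step 5
Reactants: 10 3-{[3-acetyl-4-(benzyloxy)-2,6-dihydroxyphenyl]methyl}-6-ethyl-4-hydroxy-5-methyl-2H-pyran-2-one
Product: 11 3-{[3-acetyl-4-(benzyloxy)-2,6-bis(triisopropylsilyloxy)phenyl]methyl}-6-ethyl-5-methyl-4-(triisopropylsilyloxy)-2H-pyran-2-one
Conditions: i-Pr3SiOTf (3.6 equiv), 2,6-lutidine (5 equiv), CH2Cl2, 0 °C to rt
Reagents that add atoms: triisopropylsilyl trifluoromethanesulfonate, CC(C)[Si](OS(=O)(=O)C(F)(F)F)(C(C)C)C(C)C
Why: O-Silylation of both phenols and the pyranone enol; the triflate is reactive enough for the chelated, doubly flanked hydroxyl beside the acetyl group, and 2,6-lutidine with near-stoichiometric triflate should not enolise the aryl methyl ketone.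

Step 6
Reactants: 11 3-{[3-acetyl-4-(benzyloxy)-2,6-bis(triisopropylsilyloxy)phenyl]methyl}-6-ethyl-5-methyl-4-(triisopropylsilyloxy)-2H-pyran-2-one
Product: 13 2-diazo-1-[2-(benzyloxy)-5-{[6-ethyl-5-methyl-2-oxo-4-(triisopropylsilyloxy)-2H-pyran-3-yl]methyl}-4,6-bis(triisopropylsilyloxy)phenyl]ethan-1-one, via the trifluoroacetyl ketone 12 (not isolated)
Conditions: LiN(SiMe3)2 (1.1 equiv), THF, −78 °C; CF3CO2CH2CF3 (1.2 equiv), −78 °C; then 4-acetamidobenzenesulfonyl azide (1.5 equiv), Et3N (1.5 equiv), H2O (1 equiv), MeCN, rt
Reagents that add atoms: 4-acetamidobenzenesulfonyl azide, CC(=O)Nc1ccc(cc1)S(=O)(=O)N=[N+]=[N-]; 2,2,2-trifluoroethyl trifluoroacetate, O=C(OCC(F)(F)F)C(F)(F)F (enters 12 only)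
Why: Detrifluoroacetylative diazo transfer: kinetic deprotonation of the methyl ketone and Claisen-type trifluoroacetylation give the activated 1,3-diketone 12, which undergoes Regitz diazo transfer with loss of the trifluoroacetyl group onto the sulfonamide; the bulky silyl groups are expected to resist migration to the enolate and hydrolysis in the aqueous amine stage.

Step 7
Reactants: 13 2-diazo-1-[2-(benzyloxy)-5-{[6-ethyl-5-methyl-2-oxo-4-(triisopropylsilyloxy)-2H-pyran-3-yl]methyl}-4,6-bis(triisopropylsilyloxy)phenyl]ethan-1-one
Product: 14 (2S)-6-{[6-ethyl-5-methyl-2-oxo-4-(triisopropylsilyloxy)-2H-pyran-3-yl]methyl}-2-phenyl-5,7-bis(triisopropylsilyloxy)-2,3-dihydro-4H-chromen-4-one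
Conditions: Rh2(PTTL)4 (dirhodium tetrakis[N-phthaloyl-tert-leucinate], 2 mol%) in the antipode that leads to 2S, CH2Cl2, 4 Å MS, 0 °C to rt, slow addition of 13
Reagents that add atoms: none
Why: Loss of dinitrogen at the dirhodium centre gives an electrophilic rhodium carbenoid on the future C3. It inserts through a concerted, asynchronous three-centre transition state into one benzylic C–H bond of the O1 benzyl ether, a bond made hydridic by the adjacent oxygen and the phenyl ring, and so forms C2–C3. The closest known reaction type is the dirhodium carboxylate-catalysed enantioselective intramolecular C–H insertion of ortho-alkoxyaryl diazoketones next to the ether oxygen, which gives 2-substituted chroman-4-ones. Ring C closes as a six-membered ring by 1,6-insertion, counting the carbenoid carbon as atom 1 and the benzylic carbon as atom 6. C2 is the only new stereocentre and is set by catalyst control: the phthalimido walls of the chiral carboxylate ligands decide which enantiotopic hydrogen meets the carbenoid, and the neutral conditions cannot reopen the chromanone. The step needs insertion to win over attack on the O1 lone pair (five-membered oxonium ylide, then 1,2-benzyl shift to a 2-benzylbenzofuran-3-one); O1 is an aryl ether oxygen conjugated to an acyl-bearing ring and crowded by the carbonyl, and a bulky electron-poor carboxylate catalyst at low temperature is the class that favours insertion. The O5 triisopropylsilyl ether has a shielded, weakly basic oxygen and no C–H bond within reach of a five- or six-membered transition state, the pyranone arm is meta to the carbenoid-bearing carbon and cannot reach it, and slow addition suppresses carbene dimerisation.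

Step 8
Reactants: 14 (2S)-6-{[6-ethyl-5-methyl-2-oxo-4-(triisopropylsilyloxy)-2H-pyran-3-yl]methyl}-2-phenyl-5,7-bis(triisopropylsilyloxy)-2,3-dihydro-4H-chromen-4-one
Product: 15 (2S)-6-[(6-ethyl-4-hydroxy-5-methyl-2-oxo-2H-pyran-3-yl)methyl]-5,7-dihydroxy-2-phenyl-2,3-dihydro-4H-chromen-4-one
Conditions: Bu4NF (3.3 equiv), AcOH (4 equiv), THF, 0 °C
Reagents that add atoms: none
Why: Fluoride cleavage of two aryl silyl ethers and one vinylogous silyl ester; the acetic acid buffer keeps the medium from becoming basic enough for retro-oxa-Michael opening of ring C, so C2 should keep its configuration.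

Step 9
Reactants: 15 (2S)-6-[(6-ethyl-4-hydroxy-5-methyl-2-oxo-2H-pyran-3-yl)methyl]-5,7-dihydroxy-2-phenyl-2,3-dihydro-4H-chromen-4-one; 16 3-methylbut-2-enoyl chloride
Product: 17 (2S)-6-[(6-ethyl-4-hydroxy-5-methyl-2-oxo-2H-pyran-3-yl)methyl]-5-hydroxy-4-oxo-2-phenyl-3,4-dihydro-2H-chromen-7-yl 3-methylbut-2-enoate
Conditions: 16 (1.05 equiv), pyridine (3 equiv), CH2Cl2, −20 to 0 °C; aq NaHCO3 work-up
Reagents that add atoms: none
Why: O-Acylation of the most nucleophilic free hydroxyl: the 5-hydroxyl is chelated to the C4 carbonyl and flanked on both sides, and an acyl group that lands on the acidic pyranone enol forms a vinylogous mixed anhydride that should pass it on to the 7-phenol or be cleaved on bicarbonate work-up; pyridine at low temperature avoids vinylketene formation from 16 and opening of ring C.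

Step 10
Reactants: 17 (2S)-6-[(6-ethyl-4-hydroxy-5-methyl-2-oxo-2H-pyran-3-yl)methyl]-5-hydroxy-4-oxo-2-phenyl-3,4-dihydro-2H-chromen-7-yl 3-methylbut-2-enoate
Product: 18 (2S)-6-[(6-ethyl-4-hydroxy-5-methyl-2-oxo-2H-pyran-3-yl)methyl]-5,7-dihydroxy-8-(3-methylbut-2-enoyl)-2-phenyl-2,3-dihydro-4H-chromen-4-one
Conditions: hν (254 nm, quartz), degassed MeCN, dilute, rt; run to partial conversion and recycle 17
Reagents that add atoms: none
Why: Photo-Fries rearrangement: homolysis of the aryl ester O–CO bond and in-cage recombination of the acyl and phenoxyl radicals; of the positions ortho and para to O7 only C8 bears hydrogen (C6 holds the arm, C4a the ring fusion), so a single C-acyl product is possible, and the conversion of aryl 3-methylbut-2-enoates into ortho-hydroxyaryl 2-methylpropenyl ketones by this neutral method avoids acid- or base-induced closure of the enone onto the 7-hydroxyl and leaves C2 untouched.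

## Compound list

1 | 3-pentanone | CCC(=O)CC | starting material
2 | malonyl dichloride | O=C(Cl)CC(=O)Cl | starting material
3 | 6-ethyl-4-hydroxy-5-methyl-2H-pyran-2-one | CCc1oc(=O)cc(O)c1C | intermediate
4 | 2,4,6-trihydroxybenzaldehyde | O=Cc1c(O)cc(O)cc1O | starting material
5 | benzyl bromide | BrCc1ccccc1 | starting material
6 | 4-(benzyloxy)-2,6-dihydroxybenzaldehyde | O=Cc1c(O)cc(OCc2ccccc2)cc1O | intermediate
7 | 3-{[4-(benzyloxy)-2,6-dihydroxyphenyl]methylidene}-6-ethyl-5-methyl-2H-pyran-2,4(3H)-dione (formed in the flask in step 3) | CCC1=C(C)C(=O)C(=Cc2c(O)cc(OCc3ccccc3)cc2O)C(=O)O1 | intermediate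
8 | 3-{[4-(benzyloxy)-2,6-dihydroxyphenyl]methyl}-6-ethyl-4-hydroxy-5-methyl-2H-pyran-2-one | CCc1oc(=O)c(Cc2c(O)cc(OCc3ccccc3)cc2O)c(O)c1C | intermediate
9 | 1-[6-(benzyloxy)-3-[(6-ethyl-4-hydroxy-5-methyl-2-oxo-2H-pyran-3-yl)methyl]-2,4-dihydroxyphenyl]ethan-1-iminium chloride (formed in the flask in step 4) | CCc1oc(=O)c(Cc2c(O)cc(OCc3ccccc3)c(C(C)=[NH2+])c2O)c(O)c1C.[Cl-] | intermediate
10 | 3-{[3-acetyl-4-(benzyloxy)-2,6-dihydroxyphenyl]methyl}-6-ethyl-4-hydroxy-5-methyl-2H-pyran-2-one | CCc1oc(=O)c(Cc2c(O)cc(OCc3ccccc3)c(C(C)=O)c2O)c(O)c1C | intermediate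
11 | 3-{[3-acetyl-4-(benzyloxy)-2,6-bis(triisopropylsilyloxy)phenyl]methyl}-6-ethyl-5-methyl-4-(triisopropylsilyloxy)-2H-pyran-2-one | CCc1oc(=O)c(Cc2c(O[Si](C(C)C)(C(C)C)C(C)C)cc(OCc3ccccc3)c(C(C)=O)c2O[Si](C(C)C)(C(C)C)C(C)C)c(O[Si](C(C)C)(C(C)C)C(C)C)c1C | intermediate
12 | 1-[2-(benzyloxy)-5-{[6-ethyl-5-methyl-2-oxo-4-(triisopropylsilyloxy)-2H-pyran-3-yl]methyl}-4,6-bis(triisopropylsilyloxy)phenyl]-4,4,4-trifluorobutane-1,3-dione (formed in the flask in step 6) | CCc1oc(=O)c(Cc2c(O[Si](C(C)C)(C(C)C)C(C)C)cc(OCc3ccccc3)c(C(=O)CC(=O)C(F)(F)F)c2O[Si](C(C)C)(C(C)C)C(C)C)c(O[Si](C(C)C)(C(C)C)C(C)C)c1C | intermediate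
13 | 2-diazo-1-[2-(benzyloxy)-5-{[6-ethyl-5-methyl-2-oxo-4-(triisopropylsilyloxy)-2H-pyran-3-yl]methyl}-4,6-bis(triisopropylsilyloxy)phenyl]ethan-1-one | [N-]=[N+]=CC(=O)c1c(OCc2ccccc2)cc(O[Si](C(C)C)(C(C)C)C(C)C)c(Cc2c(O[Si](C(C)C)(C(C)C)C(C)C)c(C)c(CC)oc2=O)c1O[Si](C(C)C)(C(C)C)C(C)C | intermediate
14 | (2S)-6-{[6-ethyl-5-methyl-2-oxo-4-(triisopropylsilyloxy)-2H-pyran-3-yl]methyl}-2-phenyl-5,7-bis(triisopropylsilyloxy)-2,3-dihydro-4H-chromen-4-one | CCc1oc(=O)c(Cc2c(O[Si](C(C)C)(C(C)C)C(C)C)cc3c(c2O[Si](C(C)C)(C(C)C)C(C)C)C(=O)C[C@@H](c2ccccc2)O3)c(O[Si](C(C)C)(C(C)C)C(C)C)c1C | intermediate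
15 | (2S)-6-[(6-ethyl-4-hydroxy-5-methyl-2-oxo-2H-pyran-3-yl)methyl]-5,7-dihydroxy-2-phenyl-2,3-dihydro-4H-chromen-4-one | CCc1oc(=O)c(Cc2c(O)cc3c(c2O)C(=O)C[C@@H](c2ccccc2)O3)c(O)c1C | intermediate
16 | 3-methylbut-2-enoyl chloride | CC(C)=CC(=O)Cl | starting material
17 | (2S)-6-[(6-ethyl-4-hydroxy-5-methyl-2-oxo-2H-pyran-3-yl)methyl]-5-hydroxy-4-oxo-2-phenyl-3,4-dihydro-2H-chromen-7-yl 3-methylbut-2-enoate | CCc1oc(=O)c(Cc2c(OC(=O)C=C(C)C)cc3c(c2O)C(=O)C[C@@H](c2ccccc2)O3)c(O)c1C | intermediate
18 | (2S)-6-[(6-ethyl-4-hydroxy-5-methyl-2-oxo-2H-pyran-3-yl)methyl]-5,7-dihydroxy-8-(3-methylbut-2-enoyl)-2-phenyl-2,3-dihydro-4H-chromen-4-one | CCc1oc(=O)c(Cc2c(O)c(C(=O)C=C(C)C)c3c(c2O)C(=O)C[C@@H](c2ccccc2)O3)c(O)c1C | target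

## Step count and least certain steps

Total: 10 steps. Longest linear sequence: 9 steps (4 to 18, steps 2 to 10); step 1 is a one-step branch.

Step 7 (key step). The most likely failure is diversion of the carbenoid to the O1 lone pair followed by a 1,2-shift of the benzyl group, or insertion with weak discrimination between the two enantiotopic hydrogens. A carbenoid with no donor substituent is very reactive and only loosely held in the chiral pocket. The fallback sets out from 11 and comes back at 14. Hydrogenolysis of the benzyl ether of 11 (H2, palladium on carbon, EtOAc) gives the ortho-hydroxyacetophenone F1. Condensation with N,N-dimethylformamide dimethyl acetal gives the enaminone F2, which closes on mild acid treatment to the chromone F3. Enantioselective conjugate addition of phenylboronic acid to F3 with Pd(OCOCF3)2 and the tert-butyl pyridine–oxazoline ligand enantiomer that leads to 2S then gives 14. This replaces the C–H insertion by asymmetric 1,4-arylation of a chromone, a known entry to flavanones, at the price of discarding the benzyl group.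

Step 10. The most likely failure is inefficient rearrangement: excited-state proton transfer in the chelated 5-hydroxy ketone chromophore can drain the excitation before the O–CO bond breaks. Escape of the radical pair (returning 15) and photodeconjugation of the unsaturated ester are further losses. The fallback sets out from 15 and comes back at 18, bypassing 17. Iodination of 15 at C8, the only free ring position, with N-iodosuccinimide in DMF at 0 °C gives the 8-iodoflavanone F4. Carbonylative Stille coupling of F4 with tributyl(2-methylprop-1-enyl)stannane under CO (1 atm) with the zerovalent palladium complex Pd(PPh3)4 in toluene–DMF at 70 °C, without base, gives 18.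

Step 6. The most likely failure is loss or migration of a silyl group under the lithium amide or the aqueous amine, or competing deprotonation at the 6-ethyl group of the pyranone, both of which lower the yield of the activated diketone. The fallback sets out from 11 and comes back at 13 without a strong base. Soft enolisation of 11 with Me3SiOTf and Et3N in CH2Cl2 at 0 °C gives the trimethylsilyl enol ether F5. N-Bromosuccinimide in THF at −78 °C gives the alpha-bromo ketone F6. N,N'-Ditosylhydrazine and DBU in THF at 0 °C then convert F6 into 13 by N-alkylation and double loss of sulfinate.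

Step 3. The most likely failure is slow condensation, because the aldehyde is deactivated by two ortho hydroxyl donors and an internal hydrogen bond, together with diversion of the ortho-hydroxy alkylidene into a bis-pyranone adduct. The fallback sets out from 6 and comes back at 8. Silylation of both phenols of 6 (t-BuMe2SiCl, imidazole, DMF) gives the bis-silyl aldehyde F7, which is more electrophilic and cannot form a quinone methide. The same proline and Hantzsch ester conditions with 3 give the silylated bridge compound F8, and Bu4NF buffered with AcOH returns 8.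

## Further compounds

F1 | step 7 | 3-{[3-acetyl-4-hydroxy-2,6-bis(triisopropylsilyloxy)phenyl]methyl}-6-ethyl-5-methyl-4-(triisopropylsilyloxy)-2H-pyran-2-one | CCc1oc(=O)c(Cc2c(O[Si](C(C)C)(C(C)C)C(C)C)cc(O)c(C(C)=O)c2O[Si](C(C)C)(C(C)C)C(C)C)c(O[Si](C(C)C)(C(C)C)C(C)C)c1C
F2 | step 7 | (2E)-3-(dimethylamino)-1-[5-{[6-ethyl-5-methyl-2-oxo-4-(triisopropylsilyloxy)-2H-pyran-3-yl]methyl}-2-hydroxy-4,6-bis(triisopropylsilyloxy)phenyl]prop-2-en-1-one | CCc1oc(=O)c(Cc2c(O[Si](C(C)C)(C(C)C)C(C)C)cc(O)c(C(=O)/C=C/N(C)C)c2O[Si](C(C)C)(C(C)C)C(C)C)c(O[Si](C(C)C)(C(C)C)C(C)C)c1C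
F3 | step 7 | 6-{[6-ethyl-5-methyl-2-oxo-4-(triisopropylsilyloxy)-2H-pyran-3-yl]methyl}-5,7-bis(triisopropylsilyloxy)-4H-chromen-4-one | CCc1oc(=O)c(Cc2c(O[Si](C(C)C)(C(C)C)C(C)C)cc3occc(=O)c3c2O[Si](C(C)C)(C(C)C)C(C)C)c(O[Si](C(C)C)(C(C)C)C(C)C)c1C
F4 | step 10 | (2S)-6-[(6-ethyl-4-hydroxy-5-methyl-2-oxo-2H-pyran-3-yl)methyl]-5,7-dihydroxy-8-iodo-2-phenyl-2,3-dihydro-4H-chromen-4-one | CCc1oc(=O)c(Cc2c(O)c(I)c3c(c2O)C(=O)C[C@@H](c2ccccc2)O3)c(O)c1C
F5 | step 6 | 3-{[4-(benzyloxy)-2,6-bis(triisopropylsilyloxy)-3-[1-(trimethylsilyloxy)ethenyl]phenyl]methyl}-6-ethyl-5-methyl-4-(triisopropylsilyloxy)-2H-pyran-2-one | CCc1oc(=O)c(Cc2c(O[Si](C(C)C)(C(C)C)C(C)C)cc(OCc3ccccc3)c(C(=C)O[Si](C)(C)C)c2O[Si](C(C)C)(C(C)C)C(C)C)c(O[Si](C(C)C)(C(C)C)C(C)C)c1C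
F6 | step 6 | 2-bromo-1-[2-(benzyloxy)-5-{[6-ethyl-5-methyl-2-oxo-4-(triisopropylsilyloxy)-2H-pyran-3-yl]methyl}-4,6-bis(triisopropylsilyloxy)phenyl]ethan-1-one | CCc1oc(=O)c(Cc2c(O[Si](C(C)C)(C(C)C)C(C)C)cc(OCc3ccccc3)c(C(=O)CBr)c2O[Si](C(C)C)(C(C)C)C(C)C)c(O[Si](C(C)C)(C(C)C)C(C)C)c1C
F7 | step 3 | 4-(benzyloxy)-2,6-bis(tert-butyldimethylsilyloxy)benzaldehyde | O=Cc1c(O[Si](C)(C)C(C)(C)C)cc(OCc2ccccc2)cc1O[Si](C)(C)C(C)(C)C
F8 | step 3 | 3-{[4-(benzyloxy)-2,6-bis(tert-butyldimethylsilyloxy)phenyl]methyl}-6-ethyl-4-hydroxy-5-methyl-2H-pyran-2-one | CCc1oc(=O)c(Cc2c(O[Si](C)(C)C(C)(C)C)cc(OCc3ccccc3)cc2O[Si](C)(C)C(C)(C)C)c(O)c1C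
A1 | alternative 1 | (2S)-5,7-dimethoxy-8-(3-methylbut-2-enoyl)-2-phenyl-2,3-dihydro-4H-chromen-4-one | O=C1C[C@@H](c2ccccc2)Oc2c(C(=O)C=C(C)C)c(OC)cc(OC)c12
A2 | alternative 1 | (3S)-1-[2-fluoro-4,6-dimethoxy-3-(3-methylbut-2-enoyl)phenyl]-3-hydroxy-3-phenylpropan-1-one | O=C(C[C@H](O)c1ccccc1)c1c(F)c(C(=O)C=C(C)C)c(OC)cc1OC
A3 | alternative 2 | (2S,4S)-5,7-bis(benzyloxy)-6-[(6-ethyl-4-hydroxy-5-methyl-2-oxo-2H-pyran-3-yl)methyl]-4-methoxy-2-phenyl-3,4-dihydro-2H-chromene | CCc1oc(=O)c(Cc2c(OCc3ccccc3)cc3c(c2OCc2ccccc2)[C@@H](OC)C[C@@H](c2ccccc2)O3)c(O)c1C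
A4 | alternative 2 | 4,6-bis(benzyloxy)-5-[(6-ethyl-4-hydroxy-5-methyl-2-oxo-2H-pyran-3-yl)methyl]-2-hydroxybenzaldehyde | CCc1oc(=O)c(Cc2c(OCc3ccccc3)cc(O)c(C=O)c2OCc2ccccc2)c(O)c1C
A5 | alternative 2 | styrene | C=Cc1ccccc1
A6 | alternative 3 | (2S)-6-[(6-ethyl-4-hydroxy-5-methyl-2-oxo-2H-pyran-3-yl)methyl]-5,7-dihydroxy-2-phenyl-2,3-dihydro-4H-chromen-4-one (identical with 15) | CCc1oc(=O)c(Cc2c(O)cc3c(c2O)C(=O)C[C@@H](c2ccccc2)O3)c(O)c1C
A7 | alternative 3 | (3S)-3-{4-[(6-ethyl-4-hydroxy-5-methyl-2-oxo-2H-pyran-3-yl)methyl]-3,5-dihydroxyphenoxy}-3-phenylpropanoic acid | CCc1oc(=O)c(Cc2c(O)cc(O[C@@H](CC(=O)O)c3ccccc3)cc2O)c(O)c1C
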